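**Retrosynthetic overview**

1. Atom names used here: guaiacyl–C7H2–C8H(C9H3)–C8'H(C9'H2OAc)–C7'H2–syringyl. Target 21 comes from alcohol 19 by acetylation and removal of two benzyl ethers; the C9'H2OH group of 19 stands where a boron atom sat on C8' in boronic ester 16 (Matteson homologation, then oxidation).
2. Key disconnection: the C7'–C1(syringyl) bond and, in the same operation, C8–C8'. This is a conjunctive cross-coupling of aryl triflate 14, vinyllithium and the (S)-secondary boronic ester 9 under a chiral bisphosphine–palladium catalyst, which also sets C8'.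
3. Enabling feature: C7'H2–C8'H is a two-carbon unit with the syringyl ring on one carbon and, on the other, the C8 branch plus a one-carbon oxygenated branch (C9'). That is the pattern left by a vinyl boron ate complex arylated at its CH2 end while an alkyl group migrates from boron to the boron-bearing carbon.
4. 9 comes from benzylic boronic ester 3 and ethyl carbamate 6 by (+)-sparteine-mediated lithiation–borylation (sets C8). 14 comes from syringaldehyde 10 by benzylation, Dakin oxidation and triflation.
5. No ring is formed in the route: both benzene rings are bought (vanillyl and syringyl series) and only the four-carbon chain between them is built.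

Key step: step 8

Remark 1: the ligand enantiomer in step 8 is assumed to induce at C8' the same sense as with simple primary alkyl migrating groups; if the opposite sense is found, the enantiomeric ligand is used, since C8' is set by the catalyst and not by C8.
Remark 2: halide-free vinyllithium is taken as a stock solution (made beforehand from tetravinylstannane and n-BuLi and freed from tin residues), because halide ions slow the key step.

**Route**

Step 1
Reactants: 1 4-(benzyloxy)-3-methoxybenzyl alcohol
Product: 2 4-(benzyloxy)-3-methoxybenzyl chloride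
Conditions: SOCl2, DMF (cat.), CH2Cl2, 0 °C to rt
Reagents that add atoms: thionyl chloride, O=S(Cl)Cl
Why: Deoxychlorination of an electron-rich benzylic alcohol through its chlorosulfite is reliable and leaves the aryl benzyl ether untouched.

Step 2
Reactants: 2 4-(benzyloxy)-3-methoxybenzyl chloride
Product: 3 2-[4-(benzyloxy)-3-methoxybenzyl]-4,4,5,5-tetramethyl-1,3,2-dioxaborolane
Conditions: B2pin2, Pd(dba)2 (cat.), P(4-MeOC6H4)3 (cat.), KOAc, toluene, 50 °C
Reagents that add atoms: bis(pinacolato)diboron, CC1(C)OB(OC1(C)C)B1OC(C)(C)C(C)(C)O1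
Why: Miyaura borylation of a benzylic chloride (oxidative addition, acetate-assisted transmetalation with the diboron, reductive elimination) should give the benzylic pinacol boronic ester without touching the aryl ethers.

Step 3
Reactants: 4 ethanol; 5 N,N-diisopropylcarbamoyl chloride
Product: 6 ethyl N,N-diisopropylcarbamate
Conditions: NaH, THF, 0 °C to reflux
Reagents that add atoms: none
Why: Acylation of sodium ethoxide by the carbamoyl chloride gives the hindered carbamate that later serves as directing group for lithiation and as leaving group for the 1,2-migration.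

Step 4
Reactants: 6 ethyl N,N-diisopropylcarbamate; 3 2-[4-(benzyloxy)-3-methoxybenzyl]-4,4,5,5-tetramethyl-1,3,2-dioxaborolane
Product: 9 2-[(2S)-1-[4-(benzyloxy)-3-methoxyphenyl]propan-2-yl]-4,4,5,5-tetramethyl-1,3,2-dioxaborolane, via lithiated carbamate 7 (not isolated), via boron ate complex 8 (not isolated)
Conditions: s-BuLi, (+)-sparteine, Et2O, −78 °C; then 3, −78 °C; then MgBr2·OEt2, reflux
Reagents that add atoms: none
Why: Sparteine-mediated lithiation–borylation: s-BuLi/(+)-sparteine should remove one enantiotopic proton of 6 to give the configurationally stable (R)-lithiated carbamate 7, boron takes the place of lithium with retention, and the MgBr2-promoted 1,2-migration of the benzylic group displaces the carbamate with inversion, so that C8 is set as (S) under reagent control.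

Step 5
Reactants: 10 syringaldehyde (4-hydroxy-3,5-dimethoxybenzaldehyde)
Product: 11 4-(benzyloxy)-3,5-dimethoxybenzaldehyde
Conditions: BnBr, K2CO3, DMF, 60 °C
Reagents that add atoms: benzyl bromide, BrCc1ccccc1
Why: Williamson etherification of the acidic, aldehyde-activated phenol protects the future free hydroxyl of the syringyl ring as a hydrogenolysable ether.

Step 6
Reactants: 11 4-(benzyloxy)-3,5-dimethoxybenzaldehyde
Product: 13 4-(benzyloxy)-3,5-dimethoxyphenol, via aryl formate 12 (not isolated)
Conditions: mCPBA, CH2Cl2, 0 °C to rt; aqueous Na2SO3/NaHCO3 wash; then K2CO3 (cat.), MeOH, rt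
Reagents that add atoms: mCPBA, OOC(=O)c1cccc(Cl)c1
Why: Dakin-type Baeyer–Villiger oxidation: the electron-rich aryl group migrates in the Criegee intermediate to give the aryl formate, which mild methanolysis cleaves to the phenol after the peracid has been removed.

Step 7
Reactants: 13 4-(benzyloxy)-3,5-dimethoxyphenol
Product: 14 4-(benzyloxy)-3,5-dimethoxyphenyl trifluoromethanesulfonate
Conditions: Tf2O, pyridine, CH2Cl2, 0 °C
Reagents that add atoms: trifluoromethanesulfonic anhydride, O=S(=O)(OS(=O)(=O)C(F)(F)F)C(F)(F)F
Why: O-Sulfonylation of the phenol gives an aryl triflate whose reacting carbon is flanked only by ring C–H positions and whose leaving group does not coordinate to palladium, as the key step requires.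

Step 8
Reactants: 9 2-[(2S)-1-[4-(benzyloxy)-3-methoxyphenyl]propan-2-yl]-4,4,5,5-tetramethyl-1,3,2-dioxaborolane; 14 4-(benzyloxy)-3,5-dimethoxyphenyl trifluoromethanesulfonate
Product: 16 2-[(2R,3S)-4-[4-(benzyloxy)-3-methoxyphenyl]-1-[4-(benzyloxy)-3,5-dimethoxyphenyl]-3-methylbutan-2-yl]-4,4,5,5-tetramethyl-1,3,2-dioxaborolane, via lithium vinyl borate 15 (not isolated)
Conditions: vinyllithium (halide-free), Et2O, 0 °C to rt, then solvent exchange; 14, Pd(OAc)2 (cat.), (S,S)-1,1'-bis[bis(4-methoxy-3,5-dimethylphenyl)phosphino]-2,2'-bis[(R)-α-(dimethylamino)benzyl]ferrocene (cat., the (Sp,Sp)-Mandyphos ligand), THF, 60 °C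
Reagents that add atoms: vinyllithium, [Li]C=C
Why: Oxidative addition of zerovalent palladium to triflate 14 gives a cationic divalent arylpalladium species that binds the vinyl group of the four-coordinate borate 15; this activation triggers a 1,2-metallate shift in which C8 migrates from boron to C8' anti to palladium and with retention at C8 while the Pd–C bond forms at the terminal carbon, and reductive elimination then makes the C7'–aryl bond and returns the catalyst. The closest known reaction type is the palladium-catalysed enantioselective conjunctive cross-coupling of vinylboron ate complexes with aryl triflates, used here with an enantioenriched secondary alkyl migrating group. No ring is closed. The new stereocentre C8' is controlled by the chiral bisphosphine on palladium, which selects the face of the vinyl group that is activated, so catalyst control and the stereoretentive migration together should give the (2R,3S) isomer, and any product from the minor enantiomer of 9 becomes a separable diastereomer. The step needs the metallate shift to outrun direct transfer of the vinyl or alkyl group to palladium (plain Suzuki–Miyaura products) and β-hydride elimination; the non-coordinating triflate and the halide-free medium keep palladium cationic and alkene-bound, boron carries only one migratable carbon group besides the vinyl acceptor, and the wide-bite-angle ligand favours fast reductive elimination.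

Step 9
Reactants: 16 2-[(2R,3S)-4-[4-(benzyloxy)-3-methoxyphenyl]-1-[4-(benzyloxy)-3,5-dimethoxyphenyl]-3-methylbutan-2-yl]-4,4,5,5-tetramethyl-1,3,2-dioxaborolane
Product: 19 (2R,3S)-2-[4-(benzyloxy)-3,5-dimethoxybenzyl]-4-[4-(benzyloxy)-3-methoxyphenyl]-3-methylbutan-1-ol, via chloromethyl borate 17 (not isolated), via homologated boronic ester 18 (not isolated)
Conditions: BrCH2Cl, n-BuLi, THF, −78 °C to rt; then NaOH, H2O2, THF/H2O, 0 °C to rt
Reagents that add atoms: bromochloromethane, ClCBr; hydrogen peroxide, OO
Why: Matteson homologation: chloromethyllithium formed in situ is trapped by the boronic ester at −78 °C as borate 17, warming induces 1,2-migration of C8' with retention and loss of chloride to give 18, and the stereoretentive peroxide oxidation of the primary C–B bond delivers the C9' hydroxymethyl group.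

Step 10
Reactants: 19 (2R,3S)-2-[4-(benzyloxy)-3,5-dimethoxybenzyl]-4-[4-(benzyloxy)-3-methoxyphenyl]-3-methylbutan-1-ol
Product: 20 (2R,3S)-2-[4-(benzyloxy)-3,5-dimethoxybenzyl]-4-[4-(benzyloxy)-3-methoxyphenyl]-3-methylbutyl acetate
Conditions: Ac2O, pyridine, DMAP (cat.), CH2Cl2, rt
Reagents that add atoms: acetic anhydride, CC(=O)OC(C)=O
Why: DMAP-catalysed acetylation of the only free hydroxyl group, a primary alcohol, places the acetate while both phenols are still masked.

Step 11
Reactants: 20 (2R,3S)-2-[4-(benzyloxy)-3,5-dimethoxybenzyl]-4-[4-(benzyloxy)-3-methoxyphenyl]-3-methylbutyl acetate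
Product: 21 (2R,3S)-2-(4-hydroxy-3,5-dimethoxybenzyl)-4-(4-hydroxy-3-methoxyphenyl)-3-methylbutyl acetate (CID53359579)
Conditions: H2 (1 atm), 10% Pd/C, EtOAc, rt
Reagents that add atoms: none
Why: Hydrogenolysis of the two aryl benzyl ethers on palladium frees both phenols, while the primary acetate, the aryl methyl ethers, the ArCH2–C bonds and both stereocentres are inert in this neutral, non-alcoholic medium.

**Compound list**

1 | 4-(benzyloxy)-3-methoxybenzyl alcohol | COc1cc(CO)ccc1OCc1ccccc1 | starting material
2 | 4-(benzyloxy)-3-methoxybenzyl chloride | COc1cc(CCl)ccc1OCc1ccccc1 | intermediate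
3 | 2-[4-(benzyloxy)-3-methoxybenzyl]-4,4,5,5-tetramethyl-1,3,2-dioxaborolane | COc1cc(CB2OC(C)(C)C(C)(C)O2)ccc1OCc1ccccc1 | intermediate
4 | ethanol | CCO | starting material
5 | N,N-diisopropylcarbamoyl chloride | CC(C)N(C(C)C)C(Cl)=O | starting material
6 | ethyl N,N-diisopropylcarbamate | CCOC(=O)N(C(C)C)C(C)C | intermediate
7 | (R)-1-lithioethyl N,N-diisopropylcarbamate, as its (+)-sparteine complex | C[C@@H]([Li])OC(=O)N(C(C)C)C(C)C | intermediate
8 | lithium [4-(benzyloxy)-3-methoxybenzyl][(1R)-1-(diisopropylcarbamoyloxy)ethyl](pinacolato)borate | [Li+].C[C@@H]([B-]1(Cc2ccc(OCc3ccccc3)c(OC)c2)OC(C)(C)C(C)(C)O1)OC(=O)N(C(C)C)C(C)C | intermediate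
9 | 2-[(2S)-1-[4-(benzyloxy)-3-methoxyphenyl]propan-2-yl]-4,4,5,5-tetramethyl-1,3,2-dioxaborolane | COc1cc(C[C@H](C)B2OC(C)(C)C(C)(C)O2)ccc1OCc1ccccc1 | intermediate
10 | syringaldehyde (4-hydroxy-3,5-dimethoxybenzaldehyde) | COc1cc(C=O)cc(OC)c1O | starting material
11 | 4-(benzyloxy)-3,5-dimethoxybenzaldehyde | COc1cc(C=O)cc(OC)c1OCc1ccccc1 | intermediate
12 | 4-(benzyloxy)-3,5-dimethoxyphenyl formate | COc1cc(OC=O)cc(OC)c1OCc1ccccc1 | intermediate
13 | 4-(benzyloxy)-3,5-dimethoxyphenol | COc1cc(O)cc(OC)c1OCc1ccccc1 | intermediate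
14 | 4-(benzyloxy)-3,5-dimethoxyphenyl trifluoromethanesulfonate | COc1cc(OS(=O)(=O)C(F)(F)F)cc(OC)c1OCc1ccccc1 | intermediate
15 | lithium [(2S)-1-[4-(benzyloxy)-3-methoxyphenyl]propan-2-yl](ethenyl)(pinacolato)borate | [Li+].COc1cc(C[C@H](C)[B-]2(C=C)OC(C)(C)C(C)(C)O2)ccc1OCc1ccccc1 | intermediate
16 | 2-[(2R,3S)-4-[4-(benzyloxy)-3-methoxyphenyl]-1-[4-(benzyloxy)-3,5-dimethoxyphenyl]-3-methylbutan-2-yl]-4,4,5,5-tetramethyl-1,3,2-dioxaborolane | COc1cc(C[C@H](C)[C@H](B2OC(C)(C)C(C)(C)O2)Cc2cc(OC)c(OCc3ccccc3)c(OC)c2)ccc1OCc1ccccc1 | intermediate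
17 | lithium (chloromethyl)[(2R,3S)-4-[4-(benzyloxy)-3-methoxyphenyl]-1-[4-(benzyloxy)-3,5-dimethoxyphenyl]-3-methylbutan-2-yl](pinacolato)borate | [Li+].COc1cc(C[C@H](C)[C@H]([B-]2(CCl)OC(C)(C)C(C)(C)O2)Cc2cc(OC)c(OCc3ccccc3)c(OC)c2)ccc1OCc1ccccc1 | intermediate
18 | 2-[(2R,3S)-2-[4-(benzyloxy)-3,5-dimethoxybenzyl]-4-[4-(benzyloxy)-3-methoxyphenyl]-3-methylbutyl]-4,4,5,5-tetramethyl-1,3,2-dioxaborolane | COc1cc(C[C@H](C)[C@H](CB2OC(C)(C)C(C)(C)O2)Cc2cc(OC)c(OCc3ccccc3)c(OC)c2)ccc1OCc1ccccc1 | intermediate
19 | (2R,3S)-2-[4-(benzyloxy)-3,5-dimethoxybenzyl]-4-[4-(benzyloxy)-3-methoxyphenyl]-3-methylbutan-1-ol | COc1cc(C[C@H](C)[C@H](CO)Cc2cc(OC)c(OCc3ccccc3)c(OC)c2)ccc1OCc1ccccc1 | intermediate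
20 | (2R,3S)-2-[4-(benzyloxy)-3,5-dimethoxybenzyl]-4-[4-(benzyloxy)-3-methoxyphenyl]-3-methylbutyl acetate | COc1cc(C[C@H](C)[C@H](COC(C)=O)Cc2cc(OC)c(OCc3ccccc3)c(OC)c2)ccc1OCc1ccccc1 | intermediate
21 | (2R,3S)-2-(4-hydroxy-3,5-dimethoxybenzyl)-4-(4-hydroxy-3-methoxyphenyl)-3-methylbutyl acetate | COc1cc(C[C@H](C)[C@H](COC(C)=O)Cc2cc(OC)c(O)c(OC)c2)ccc1O | target

**Step count and risks**

Total step count: 11 steps.
Longest linear sequence: 7 steps (steps 1, 2, 4, 8, 9, 10, 11; the syringyl branch 5, 6, 7, 8, 9, 10, 11 is equally long).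

Steps most likely to fail:

1. Step 8. What may go wrong: direct transfer of the vinyl group from boron to palladium (plain cross-coupling) may compete, the metallate shift of the hindered secondary alkyl group may be slow, and the neighbouring C8 centre may erode facial selectivity at C8'. Fallback, setting out from 9 and coming back at 16, forming the same C7'–aryl bond by a two-component coupling: Zweifel olefination of 9 (vinyllithium, THF, −78 °C; I2; NaOMe, MeOH) should give, with retention at C8, (S)-1-(benzyloxy)-2-methoxy-4-(2-methylbut-3-en-1-yl)benzene F1. Platinum-catalysed enantioselective diboration of F1 (Pt(dba)3, the TADDOL-derived phosphonite enantiomer that gives the (2R) centre, B2pin2, THF, 60 °C) should give 2,2'-[(2R,3S)-4-[4-(benzyloxy)-3-methoxyphenyl]-3-methylbutane-1,2-diyl]bis(4,4,5,5-tetramethyl-1,3,2-dioxaborolane) F2 under catalyst control. The primary C–B bond of F2 alone is then coupled (Pd(OAc)2, RuPhos, KOH, THF/H2O, 70 °C) with 2-(benzyloxy)-5-bromo-1,3-dimethoxybenzene F3 (from commercial 4-bromo-2,6-dimethoxyphenol, BnBr, K2CO3), the secondary boronic ester staying untouched, to give 16.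

2. Step 4. What may go wrong: incomplete 1,2-migration of the ate complex, competing deprotonation of the acidic benzylic boronic ester by the lithiated carbamate, or partial loss of configuration of the lithiated carbamate. Fallback, setting out from 2 and coming back at 9, with the C8 centre set by catalytic alkene protoboration instead of by deprotonation: copper-catalysed coupling of 2 with vinylmagnesium bromide (CuI cat., THF, 0 °C) should give 4-allyl-1-(benzyloxy)-2-methoxybenzene F4. Copper-catalysed enantioselective Markovnikov protoboration of F4 (CuCl, a bulky P-stereogenic bisphosphine of the QuinoxP* family, B2pin2, KOt-Bu, MeOH, THF) should then place boron on the internal carbon and give 9.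

3. Step 9. What may go wrong: incomplete capture of the hindered secondary boronic ester by the short-lived carbenoid, or a second insertion into the less hindered primary boronic ester. Fallback, setting out from 16 and coming back at 19, with C9' brought in as a vinyl group and cut back: Zweifel olefination of 16 (vinyllithium, THF, −78 °C; I2; NaOMe, MeOH) should give, with retention at C8', 1-(benzyloxy)-4-[(2S,3S)-3-[4-(benzyloxy)-3,5-dimethoxybenzyl]-2-methylpent-4-en-1-yl]-2-methoxybenzene F5. Lemieux–Johnson cleavage of F5 (OsO4 cat., NaIO4, 2,6-lutidine, dioxane/H2O) should give (2R,3S)-2-[4-(benzyloxy)-3,5-dimethoxybenzyl]-4-[4-(benzyloxy)-3-methoxyphenyl]-3-methylbutanal F6, which is reduced at once (NaBH4, MeOH, 0 °C) to 19 before the α-centre can epimerise.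

**Further compounds**

F1 | step 8 | (S)-1-(benzyloxy)-2-methoxy-4-(2-methylbut-3-en-1-yl)benzene | COc1cc(C[C@H](C)C=C)ccc1OCc1ccccc1
F2 | step 8 | 2,2'-[(2R,3S)-4-[4-(benzyloxy)-3-methoxyphenyl]-3-methylbutane-1,2-diyl]bis(4,4,5,5-tetramethyl-1,3,2-dioxaborolane) | COc1cc(C[C@H](C)[C@H](B2OC(C)(C)C(C)(C)O2)CB2OC(C)(C)C(C)(C)O2)ccc1OCc1ccccc1
F3 | step 8 | 2-(benzyloxy)-5-bromo-1,3-dimethoxybenzene | COc1cc(Br)cc(OC)c1OCc1ccccc1
F4 | step 4 | 4-allyl-1-(benzyloxy)-2-methoxybenzene | COc1cc(CC=C)ccc1OCc1ccccc1
F5 | step 9 | 1-(benzyloxy)-4-[(2S,3S)-3-[4-(benzyloxy)-3,5-dimethoxybenzyl]-2-methylpent-4-en-1-yl]-2-methoxybenzene | COc1cc(C[C@H](C)[C@H](C=C)Cc2cc(OC)c(OCc3ccccc3)c(OC)c2)ccc1OCc1ccccc1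
F6 | step 9 | (2R,3S)-2-[4-(benzyloxy)-3,5-dimethoxybenzyl]-4-[4-(benzyloxy)-3-methoxyphenyl]-3-methylbutanal | COc1cc(C[C@H](C)[C@H](C=O)Cc2cc(OC)c(OCc3ccccc3)c(OC)c2)ccc1OCc1ccccc1
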